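The carbocycle is disconnected at C2–C3. C2 is the only ring carbon without oxygen and C1 carries the one-carbon branch C7, so the six ring carbons map onto a 6-deoxyhexos-5-ulose from L-rhamnose: its methyl group becomes C2, its ketone carbon C1, its aldehyde carbon C3, and its three oxygenated carbons supply C4, C5 and C6 in the required cis, trans order. One D-proline-mediated intramolecular aldol forms the C2–C3 bond, closes the cyclohexane ring and sets the C3 carbinol. The precursor is the open-chain keto aldehyde with silyl ethers on the future O4 and O6 and a 4-methoxybenzyl ether on the future O5, the later benzoate site.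

Key step: step 7

Remark: carbocycles are numbered as in the target (C1 bears C7, C2 is the oxygen-free ring carbon) and sugars by sugar numbering; TBS = tert-butyldimethylsilyl, PMB = 4-methoxybenzyl, Bz = benzoyl, Tf = trifluoromethanesulfonyl; L-rhamnose is assumed to be used as its commercial monohydrate.

Step 1
Reactants: 1 L-rhamnose
Product: 2 allyl α-L-rhamnopyranoside
Conditions: allyl alcohol (solvent), TfOH (cat.), 80 °C; then Et3N
Reagents that add atoms: allyl alcohol, C=CCO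
Why: Fischer glycosidation under thermodynamic control, in which the anomeric effect favours the axial (α) allyloxy group of the pyranoside and C2–C5 are untouched.

Step 2
Reactants: 2 allyl α-L-rhamnopyranoside; 3 4-methoxybenzyl chloride
Product: 5 allyl 3-O-PMB-α-L-rhamnopyranoside, via 2,3-O-dibutylstannylene acetal 4 (not isolated)
Conditions: Bu2SnO, toluene, reflux (−H2O); then 3, Bu4NI, 90 °C
Reagents that add atoms: none
Why: Regioselective stannylene-acetal alkylation, in which the five-membered dibutylstannylene on the cis-2,3-diol activates the equatorial O3, so the PMB ether goes to O3 and O2 and O4 stay free.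

Step 3
Reactants: 5 allyl 3-O-PMB-α-L-rhamnopyranoside
Product: 6 allyl 2,4-bis-O-TBS-3-O-PMB-α-L-rhamnopyranoside
Conditions: TBSOTf (2.6 equiv), 2,6-lutidine, CH2Cl2, 0 °C to rt
Reagents that add atoms: tert-butyldimethylsilyl trifluoromethanesulfonate, CC(C)(C)[Si](C)(C)OS(=O)(=O)C(F)(F)F
Why: Silyl ether formation with a silyl triflate and a hindered pyridine base is forceful enough for the axial O2 and for O4, and no stereocentre is touched.

Step 4
Reactants: 6 allyl 2,4-bis-O-TBS-3-O-PMB-α-L-rhamnopyranoside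
Product: 8 2,4-bis-O-TBS-3-O-PMB-L-rhamnopyranose, via prop-1-enyl glycoside 7 (not isolated)
Conditions: [Ir(C8H12)(PMePh2)2]PF6 (2 mol%, activated with H2), THF, rt; then I2, NaHCO3, THF/H2O, 0 °C
Reagents that add atoms: none
Why: Iridium-hydride-mediated isomerisation of the allyl to the prop-1-enyl glycoside and iodonium-induced hydrolysis of that enol ether free the hemiacetal under nearly neutral conditions that spare silyl and PMB ethers.

Step 5
Reactants: 8 2,4-bis-O-TBS-3-O-PMB-L-rhamnopyranose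
Product: 9 2,4-bis-O-TBS-3-O-PMB-L-rhamnitol
Conditions: NaBH4, EtOH, 0 °C
Reagents that add atoms: none
Why: Borohydride reduction of the aldehyde form in equilibrium with the lactol gives the open-chain 1,5-diol, and the cold protic medium holds the alkoxides as borates and so limits 1,2-silyl shifts.

Step 6
Reactants: 9 2,4-bis-O-TBS-3-O-PMB-L-rhamnitol
Product: 10 2,4-bis-O-TBS-6-deoxy-3-O-PMB-L-lyxo-hexos-5-ulose
Conditions: (COCl)2, DMSO, CH2Cl2, −78 °C; then i-Pr2NEt, −78 to −20 °C; used crude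
Reagents that add atoms: none
Why: Swern oxidation turns both hydroxyls into alkoxysulfonium ions before the base is added, so aldehyde and ketone arise together and no lactol or lactone can form, while the hindered base at low temperature protects the two α-stereocentres.

Step 7
Reactants: 10 2,4-bis-O-TBS-6-deoxy-3-O-PMB-L-lyxo-hexos-5-ulose
Product: 11 (3R,4S,5S,6R)-4,6-bis(TBSO)-3-hydroxy-5-(PMBO)cyclohexan-1-one
Conditions: D-proline (30 mol%), DMSO, rt
Reagents that add atoms: none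
Why: D-Proline condenses with the methyl ketone (the α-branched aldehyde is a poor enamine donor) to the less substituted enamine, whose CH2 terminus (C2) adds to the aldehyde carbon (C3) while the carboxylic acid protonates the developing alkoxide, and hydrolysis of the iminium ion returns the β-hydroxy ketone and the catalyst. The closest known reactions are the Hajos–Parrish cyclisation and the aldol ring closure of hexos-5-uloses that forms the carbonyl stage of the Ferrier carbocyclisation. The six-membered carbocycle closes in the 6-(enolendo)-exo-trig mode, because both enamine carbons (C1 and C2) become ring members and the aldehyde oxygen stays outside the ring. C3 is the only new stereocentre: in the acid-bridged transition state the aldehyde oxygen must sit pseudo-axial on the enamine face that carries the carboxyl group, and for the anti-enamine of D-proline this face corresponds to the half-chair with O5 and O6 pseudo-equatorial and O4 pseudo-axial, which should deliver the 3-hydroxyl trans to O4 (3R) and avoids the syn-axial O3/O5 contact that the L-catalyst would impose. Regioselectivity is secured by the substrate, since the other α-carbon of the ketone (C6) could only close a four-membered ring, and the neutral medium at room temperature is needed to keep the β-alkoxy aldehyde from E1cB loss of the PMB-oxy group and the ketol from dehydration.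

Step 8
Reactants: 11 (3R,4S,5S,6R)-4,6-bis(TBSO)-3-hydroxy-5-(PMBO)cyclohexan-1-one
Product: 12 (3R,4R,5S,6R)-3,4,6-tris(TBSO)-5-(PMBO)cyclohexan-1-one
Conditions: TBSOTf (1.2 equiv), 2,6-lutidine, CH2Cl2, −78 °C
Reagents that add atoms: tert-butyldimethylsilyl trifluoromethanesulfonate, CC(C)(C)[Si](C)(C)OS(=O)(=O)C(F)(F)F
Why: O-Silylation with a silyl triflate and 2,6-lutidine at −78 °C is faster than enolisation, so the β-hydroxy ketone is capped without E1cB dehydration.

Step 9
Reactants: 12 (3R,4R,5S,6R)-3,4,6-tris(TBSO)-5-(PMBO)cyclohexan-1-one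
Product: 14 (3R,4R,5S,6R)-3,4,6-tris(TBSO)-5-(PMBO)cyclohex-1-en-1-yl trifluoromethanesulfonate, via potassium enolate 13 (not isolated)
Conditions: KN(SiMe3)2 (1.2 equiv) added to 12 and 2-[bis(trifluoromethylsulfonyl)amino]-5-chloropyridine (1.3 equiv), THF, −78 °C
Reagents that add atoms: 2-[bis(trifluoromethylsulfonyl)amino]-5-chloropyridine, O=S(=O)(N(c1ccc(Cl)cn1)S(=O)(=O)C(F)(F)F)C(F)(F)F
Why: Kinetic enolisation by the bulky amide takes a proton from the unhindered C2 methylene and not from the shielded α-silyloxy methine C6, and the triflimide already present traps the enolate on oxygen (enol triflate formation) before it can expel the C3 silyloxy group.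

Step 10
Reactants: 14 (3R,4R,5S,6R)-3,4,6-tris(TBSO)-5-(PMBO)cyclohex-1-en-1-yl trifluoromethanesulfonate
Product: 15 methyl (3R,4R,5R,6S)-3,4,6-tris(TBSO)-5-(PMBO)cyclohex-1-ene-1-carboxylate
Conditions: Pd(OAc)2 (10 mol%), PPh3 (20 mol%), CO (1 atm), MeOH, Et3N, DMF, 40 °C
Reagents that add atoms: carbon monoxide, [C-]#[O+]; methanol, CO
Why: Palladium-catalysed alkoxycarbonylation, in which zerovalent palladium adds oxidatively to the C1–OTf bond, CO inserts and methanol cleaves the acylpalladium species, installs C7 with the C1=C2 double bond fixed in place.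

Step 11
Reactants: 15 methyl (3R,4R,5R,6S)-3,4,6-tris(TBSO)-5-(PMBO)cyclohex-1-ene-1-carboxylate
Product: 16 methyl (3R,4R,5R,6S)-3,4,6-tris(TBSO)-5-hydroxycyclohex-1-ene-1-carboxylate
Conditions: DDQ, CH2Cl2/pH 7 phosphate buffer, 0 °C to rt
Reagents that add atoms: none
Why: Oxidative PMB cleavage, in which DDQ abstracts hydride from the electron-rich benzylic position and water hydrolyses the oxocarbenium ion, leaves silyl ethers and the electron-poor enoate untouched and is run before any oxidisable allylic alcohol is present.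

Step 12
Reactants: 16 methyl (3R,4R,5R,6S)-3,4,6-tris(TBSO)-5-hydroxycyclohex-1-ene-1-carboxylate
Product: 17 [(3R,4R,5R,6S)-3,4,6-tris(TBSO)-5-hydroxycyclohex-1-en-1-yl]methanol
Conditions: i-Bu2AlH (4 equiv), CH2Cl2, −78 to 0 °C; aq. KNaC4H4O6
Reagents that add atoms: none
Why: 1,2-Reduction of the conjugated ester by the aluminium hydride gives the primary allylic alcohol, and silyl ethers and the alkene are inert to it.

Step 13
Reactants: 17 [(3R,4R,5R,6S)-3,4,6-tris(TBSO)-5-hydroxycyclohex-1-en-1-yl]methanol; 18 benzoyl chloride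
Product: 19 [(3R,4R,5R,6S)-5-(benzoyloxy)-3,4,6-tris(TBSO)cyclohex-1-en-1-yl]methyl benzoate
Conditions: 18 (3 equiv), pyridine, DMAP (cat.), CH2Cl2, 0 °C to rt
Reagents that add atoms: none
Why: DMAP-catalysed acylation esterifies the only two free hydroxyls, the primary allylic O7 and the secondary O5.

Step 14
Reactants: 19 [(3R,4R,5R,6S)-5-(benzoyloxy)-3,4,6-tris(TBSO)cyclohex-1-en-1-yl]methyl benzoate
Product: 20 [(3R,4S,5R,6S)-5-(benzoyloxy)-3,4,6-trihydroxycyclohex-1-en-1-yl]methyl benzoate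
Conditions: HF·pyridine, pyridine/THF, 0 °C to rt
Reagents that add atoms: none
Why: Fluoride-driven desilylation (strong Si–F bond) in a buffered acidic medium removes all three silyl ethers without forming alkoxides, so the benzoates are expected to stay on O5 and O7.

Compound list
1 | L-rhamnose (6-deoxy-L-mannose) | C[C@H](O)[C@H](O)[C@@H](O)[C@@H](O)C=O | starting material
2 | allyl α-L-rhamnopyranoside | C=CCO[C@@H]1O[C@@H](C)[C@H](O)[C@@H](O)[C@H]1O | intermediate
3 | 4-methoxybenzyl chloride | COc1ccc(CCl)cc1 | starting material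
4 | allyl 2,3-O-(dibutylstannylene)-α-L-rhamnopyranoside | C=CCO[C@@H]1O[C@@H](C)[C@H](O)[C@H]2O[Sn](CCCC)(CCCC)O[C@@H]12 | intermediate (not isolated)
5 | allyl 3-O-PMB-α-L-rhamnopyranoside | C=CCO[C@@H]1O[C@@H](C)[C@H](O)[C@@H](OCc2ccc(OC)cc2)[C@H]1O | intermediate
6 | allyl 2,4-bis-O-TBS-3-O-PMB-α-L-rhamnopyranoside | C=CCO[C@@H]1O[C@@H](C)[C@H](O[Si](C)(C)C(C)(C)C)[C@@H](OCc2ccc(OC)cc2)[C@H]1O[Si](C)(C)C(C)(C)C | intermediate
7 | (E)-prop-1-enyl 2,4-bis-O-TBS-3-O-PMB-α-L-rhamnopyranoside | C/C=C/O[C@@H]1O[C@@H](C)[C@H](O[Si](C)(C)C(C)(C)C)[C@@H](OCc2ccc(OC)cc2)[C@H]1O[Si](C)(C)C(C)(C)C | intermediate (not isolated)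
8 | 2,4-bis-O-TBS-3-O-PMB-L-rhamnopyranose (anomer mixture) | OC1O[C@@H](C)[C@H](O[Si](C)(C)C(C)(C)C)[C@@H](OCc2ccc(OC)cc2)[C@H]1O[Si](C)(C)C(C)(C)C | intermediate
9 | 2,4-bis-O-TBS-3-O-PMB-L-rhamnitol, (2S,3S,4S,5S)-2,4-bis(TBSO)-3-(PMBO)hexane-1,5-diol | C[C@H](O)[C@H](O[Si](C)(C)C(C)(C)C)[C@@H](OCc1ccc(OC)cc1)[C@@H](O[Si](C)(C)C(C)(C)C)CO | intermediate
10 | 2,4-bis-O-TBS-6-deoxy-3-O-PMB-L-lyxo-hexos-5-ulose, (2R,3S,4R)-2,4-bis(TBSO)-3-(PMBO)-5-oxohexanal | CC(=O)[C@H](O[Si](C)(C)C(C)(C)C)[C@@H](OCc1ccc(OC)cc1)[C@@H](O[Si](C)(C)C(C)(C)C)C=O | intermediate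
11 | (3R,4S,5S,6R)-4,6-bis(TBSO)-3-hydroxy-5-(PMBO)cyclohexan-1-one | O=C1C[C@@H](O)[C@H](O[Si](C)(C)C(C)(C)C)[C@H](OCc2ccc(OC)cc2)[C@H]1O[Si](C)(C)C(C)(C)C | intermediate
12 | (3R,4R,5S,6R)-3,4,6-tris(TBSO)-5-(PMBO)cyclohexan-1-one | O=C1C[C@@H](O[Si](C)(C)C(C)(C)C)[C@H](O[Si](C)(C)C(C)(C)C)[C@H](OCc2ccc(OC)cc2)[C@H]1O[Si](C)(C)C(C)(C)C | intermediate
13 | potassium (3R,4R,5S,6R)-3,4,6-tris(TBSO)-5-(PMBO)cyclohex-1-en-1-olate | [K+].[O-]C1=C[C@@H](O[Si](C)(C)C(C)(C)C)[C@H](O[Si](C)(C)C(C)(C)C)[C@H](OCc2ccc(OC)cc2)[C@H]1O[Si](C)(C)C(C)(C)C | intermediate (not isolated)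
14 | (3R,4R,5S,6R)-3,4,6-tris(TBSO)-5-(PMBO)cyclohex-1-en-1-yl trifluoromethanesulfonate | O=S(=O)(OC1=C[C@@H](O[Si](C)(C)C(C)(C)C)[C@H](O[Si](C)(C)C(C)(C)C)[C@H](OCc2ccc(OC)cc2)[C@H]1O[Si](C)(C)C(C)(C)C)C(F)(F)F | intermediate
15 | methyl (3R,4R,5R,6S)-3,4,6-tris(TBSO)-5-(PMBO)cyclohex-1-ene-1-carboxylate | COC(=O)C1=C[C@@H](O[Si](C)(C)C(C)(C)C)[C@H](O[Si](C)(C)C(C)(C)C)[C@H](OCc2ccc(OC)cc2)[C@H]1O[Si](C)(C)C(C)(C)C | intermediate
16 | methyl (3R,4R,5R,6S)-3,4,6-tris(TBSO)-5-hydroxycyclohex-1-ene-1-carboxylate | COC(=O)C1=C[C@@H](O[Si](C)(C)C(C)(C)C)[C@H](O[Si](C)(C)C(C)(C)C)[C@H](O)[C@H]1O[Si](C)(C)C(C)(C)C | intermediate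
17 | [(3R,4R,5R,6S)-3,4,6-tris(TBSO)-5-hydroxycyclohex-1-en-1-yl]methanol | OCC1=C[C@@H](O[Si](C)(C)C(C)(C)C)[C@H](O[Si](C)(C)C(C)(C)C)[C@H](O)[C@H]1O[Si](C)(C)C(C)(C)C | intermediate
18 | benzoyl chloride | O=C(Cl)c1ccccc1 | starting material
19 | [(3R,4R,5R,6S)-5-(benzoyloxy)-3,4,6-tris(TBSO)cyclohex-1-en-1-yl]methyl benzoate | O=C(OCC1=C[C@@H](O[Si](C)(C)C(C)(C)C)[C@H](O[Si](C)(C)C(C)(C)C)[C@H](OC(=O)c2ccccc2)[C@H]1O[Si](C)(C)C(C)(C)C)c1ccccc1 | intermediate
20 | [(3R,4S,5R,6S)-5-(benzoyloxy)-3,4,6-trihydroxycyclohex-1-en-1-yl]methyl benzoate | O=C(OCC1=C[C@@H](O)[C@H](O)[C@H](OC(=O)c2ccccc2)[C@H]1O)c1ccccc1 | target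

Total step count: 14. Longest linear sequence: 14 steps, from L-rhamnose (1) to the target (20).

Steps most likely to fail

Step 7 (ring-closing aldol). The facial selectivity at C3 may be poor or reversed, because the half-chair that D-proline selects places the C6 silyloxy group pseudo-equatorial, where it meets allylic strain against the pyrrolidine ring. E1cB loss of the PMB-oxy group or dehydration of the ketol may also compete. The fallback sets the C3 oxygen after the ring is closed. Keto aldehyde 10 is cyclised without regard to C3 (step 7 conditions or pyrrolidinium acetate, CH2Cl2), which gives 11 together with its 3-epimer, (3S,4S,5S,6R)-4,6-bis(TBSO)-3-hydroxy-5-(PMBO)cyclohexan-1-one F1. The mixture is mesylated (MsCl, Et3N, CH2Cl2, 0 °C) to the 3-O-mesylates of both epimers F2, which eliminate in the same flask to (4S,5S,6R)-4,6-bis(TBSO)-5-(PMBO)cyclohex-2-en-1-one F3. Weitz–Scheffer epoxidation (t-BuOOH, benzyltrimethylammonium hydroxide, THF, 0 °C) should add to the face opposite the C4 silyloxy group and give (2S,3R,4R,5S,6R)-4,6-bis(TBSO)-2,3-epoxy-5-(PMBO)cyclohexan-1-one F4. Reductive cleavage of the C2–O bond with Na[PhSeB(OEt)3] (from (PhSe)2 and NaBH4, EtOH, AcOH, 0 °C) then comes back to ketol 11 with the 3-hydroxyl trans to O4.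

Step 9 (enol triflate). Enolisation may go toward C6, or the C2 enolate may expel the C3 silyloxy group before it is trapped. The fallback attaches C7 without any enolate. Ketone 12 is methylenated with Cp2TiMe2 (toluene, 65 °C) to (3R,4R,5R,6S)-3,4,6-tris(TBSO)-5-(PMBO)-1-methylidenecyclohexane F5. Epoxidation (mCPBA, NaHCO3, CH2Cl2) gives the spiro-epoxide, 1-oxaspiro[2.5]octane with the same four ether groups, both epimers at the spiro carbon F6. Diethylaluminium 2,2,6,6-tetramethylpiperidide (toluene, 0 °C) should remove a C2 hydrogen in a syn-elimination and open the epoxide to [(3R,4R,5R,6S)-3,4,6-tris(TBSO)-5-(PMBO)cyclohex-1-en-1-yl]methanol F7. DDQ (CH2Cl2/pH 7 buffer) then cleaves the PMB ether and the route is rejoined at diol 17.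

Step 6 (double oxidation). The amine base may epimerise the carbon next to the new aldehyde or trigger E1cB loss of the PMB-oxy group, and incomplete activation may divert material to a lactol. The fallback unveils the two carbonyls one at a time, the aldehyde last and under neutral conditions, and bypasses step 5 as well. Lactol 8 is methylenated in a Wittig reaction (Ph3P=CH2, THF, 0 °C) to 1,2,7-trideoxy-3,5-di-O-TBS-4-O-PMB-L-manno-hept-1-enitol F8. The free secondary hydroxyl is oxidised with Dess–Martin periodinane (NaHCO3, CH2Cl2) to (3R,4S,5S)-3,5-bis(TBSO)-4-(PMBO)hept-6-en-2-one F9. Lemieux–Johnson cleavage of the terminal alkene (OsO4 cat., NaIO4, 2,6-lutidine, dioxane/H2O) then releases keto aldehyde 10.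

Further compounds
F1 | step 7 | (3S,4S,5S,6R)-4,6-bis(TBSO)-3-hydroxy-5-(PMBO)cyclohexan-1-one | O=C1C[C@H](O)[C@H](O[Si](C)(C)C(C)(C)C)[C@H](OCc2ccc(OC)cc2)[C@H]1O[Si](C)(C)C(C)(C)C
F2 | step 7 | 3-O-methanesulfonate of (4R,5S,6R)-4,6-bis(TBSO)-3-hydroxy-5-(PMBO)cyclohexan-1-one, both C3 epimers | O=C1CC(OS(C)(=O)=O)[C@H](O[Si](C)(C)C(C)(C)C)[C@H](OCc2ccc(OC)cc2)[C@H]1O[Si](C)(C)C(C)(C)C
F3 | step 7 | (4S,5S,6R)-4,6-bis(TBSO)-5-(PMBO)cyclohex-2-en-1-one | O=C1C=C[C@H](O[Si](C)(C)C(C)(C)C)[C@H](OCc2ccc(OC)cc2)[C@H]1O[Si](C)(C)C(C)(C)C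
F4 | step 7 | (2S,3R,4R,5S,6R)-4,6-bis(TBSO)-2,3-epoxy-5-(PMBO)cyclohexan-1-one | O=C1[C@H]2O[C@H]2[C@H](O[Si](C)(C)C(C)(C)C)[C@H](OCc2ccc(OC)cc2)[C@H]1O[Si](C)(C)C(C)(C)C
F5 | step 9 | (3R,4R,5R,6S)-3,4,6-tris(TBSO)-5-(PMBO)-1-methylidenecyclohexane | C=C1C[C@@H](O[Si](C)(C)C(C)(C)C)[C@H](O[Si](C)(C)C(C)(C)C)[C@H](OCc2ccc(OC)cc2)[C@H]1O[Si](C)(C)C(C)(C)C
F6 | step 9 | spiro-epoxide of F5 (1-oxaspiro[2.5]octane, both epimers at the spiro carbon) | C1OC12C[C@@H](O[Si](C)(C)C(C)(C)C)[C@H](O[Si](C)(C)C(C)(C)C)[C@H](OCc3ccc(OC)cc3)[C@H]2O[Si](C)(C)C(C)(C)C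
F7 | step 9 | [(3R,4R,5R,6S)-3,4,6-tris(TBSO)-5-(PMBO)cyclohex-1-en-1-yl]methanol | OCC1=C[C@@H](O[Si](C)(C)C(C)(C)C)[C@H](O[Si](C)(C)C(C)(C)C)[C@H](OCc2ccc(OC)cc2)[C@H]1O[Si](C)(C)C(C)(C)C
F8 | step 6 | 1,2,7-trideoxy-3,5-di-O-TBS-4-O-PMB-L-manno-hept-1-enitol | C[C@H](O)[C@H](O[Si](C)(C)C(C)(C)C)[C@@H](OCc1ccc(OC)cc1)[C@@H](O[Si](C)(C)C(C)(C)C)C=C
F9 | step 6 | (3R,4S,5S)-3,5-bis(TBSO)-4-(PMBO)hept-6-en-2-one | CC(=O)[C@H](O[Si](C)(C)C(C)(C)C)[C@@H](OCc1ccc(OC)cc1)[C@@H](O[Si](C)(C)C(C)(C)C)C=C
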